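The data are simulated for substances that don't exist; scatter was added.

I decided to count acid rather than base in this flask.

| flask | electrophile | free base | protonated nucleophile | remark | time |
|---|---|---|---|---|---|
| grey | 0.58 M | 0.70 equiv | 2 equiv | run made earlier |  |
| ochre | 0.58 M | 1.1 equiv | 2 equiv | run made earlier |  |
| teal | 1.2 M | 0.50 equiv | 2 equiv | run made earlier |  |
| flask | 0.58 M | 0.500 equiv | 2.00 equiv |  | 2.0 h |

- grey (time / min: target / %, side product / %): 6.00: 68, 1; 20.0: 93, 6; 30.0: 92, 7; 50.0: 94, 5; 80.0: 93, 5
- ochre (time / min: target / %, side product / %): 6.00: 78, 0; 20.0: 95, 5; 30.0: 93, 7; 50.0: 94, 7; 80.0: 94, 10
- teal (time / min: target / %, side product / %): 6.00: 64, 4; 20.0: 88, 12; 30.0: 90, 9; 50.0: 89, 12; 80.0: 87, 14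

(each reading ± 1.5 percentage points)



1. concentration of target at 2.0 h, in M
2. concentration of side product at 2.0 h, in M
3. concentration of free base at 2.0 h, in M

First question: does electrophile matter at 2.0 h? In the teal run, with the same equivalents of free base as this flask, target and side product read 100 % together by 20.0 min, and 2.0 h is 6.00 times that. So I took conversion in this flask as complete, and the target near the grey reading of 93 %.

Second question: can the free base stay free? I assumed that each protonated nucleophile brings one acid and that each electrophile converted sets one more free. I therefore reckoned the acid load: acid in play, as equivalents of protonated nucleophile plus one, per equivalent of free base charged. Here it came to 6.00. On the charge, the acid outnumbers the base, so I expected the free base in this flask to end below its charge.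

Third question: how much stays free? As a rough guess of my own for this flask at 2.0 h, not derived from the runs, I put the free share of the base at one part in the load, which gave 0.0483 M of free base, below the forecast's figure.

The forecast gave 0.54 M of target, 0.036 M of side product and 0.27 M of free base, the base being “probably mostly retained”.

The flask gave 0.532 M of target, 0.0478 M of side product and 0.0611 M of free base.

    acid set free + target → side product (k = 0.00338 /M/s)
    nucleophile + acid set free ⇌ idle adduct, settled at all times (K = 340 /M)
    nucleophile + acid set free ⇌ protonated nucleophile, settled at all times (K = 460 /M)
    acid set free + free base ⇌ salt of the base, settled at all times (K = 5800 /M)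
    electrophile + nucleophile → acid set free + target (k = 0.0848 /M/s)
    acid set free → by-product carried off (k = 0.0368 /s)

In this flask at 2.00 h the salt of the base, its resting state, stood at 0.229 M, more than the free base. The free share of the charged base was 21 % against one part in 6.00, so the guess came out low by a factor of 1.27.

A neighbour flask, otherwise like this one, with 5.00 equiv of protonated nucleophile has a load of 12.0, twice this flask's, so the same guess gives 0.0242 M of free base there at 2.0 h. The computed value is 0.0275 M.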